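## Retrosynthetic overview

- The hydroxy-p-quinone (ring C, formed last) comes from oxidative unmasking of a dithiane-protected bicyclic 1,2,4-trione, which is oxidised in the same flask.
- Ring C is annulated onto a γ,γ-disubstituted cyclohexenone: lithiated ethyl 1,3-dithiane-2-carboxylate (a glyoxylate acyl-anion equivalent) bonds to the enone β-carbon, an isovaleryl unit is added at the α-carbon, and a Dieckmann condensation closes the ring.
- The enone comes from an α-quaternary cyclohexanone by 1,3-carbonyl transposition (enol triflate, hydrogenolysis, allylic oxidation).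
- Ring B is bought as 2-methylcyclohexenone; both stereocentres are set in one flask by Cu-catalysed asymmetric conjugate addition of isopropenyl and anti-selective Michael trapping with methyl acrylate.

Assumption: the antipode of the chiral NHC–Cu ligand in step 1 (both are accessible) is the one that gives the (6S) ketone; all locants are those of the systematic names given.

## Route

Step 1
Reactants: 1 2-methylcyclohex-2-en-1-one; 2 isopropenylmagnesium bromide; 3 methyl acrylate
Product: 5 methyl 3-[(1S,6S)-1-methyl-2-oxo-6-(prop-1-en-2-yl)cyclohexyl]propanoate, via magnesium enolate 4 (not isolated)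
Conditions: Cu(OTf)2 (3 mol%), chiral imidazolinium NHC precursor (4 mol%), 2 (1.3 equiv), Et2O, −30 °C; then DMPU, 3 (2 equiv), −40 → 0 °C; 1 M HCl
Reagents that add atoms: none
Why: Cu-catalysed asymmetric conjugate addition of the alkenyl Grignard reagent sets the isopropenyl-bearing centre (S) under ligand control, and the fully substituted magnesium enolate 4 then adds to methyl acrylate anti to the adjacent isopropenyl group, fixing the quaternary centre (S) with the ester chain trans to isopropenyl (three-component conjugate addition/enolate trapping).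

Step 2
Reactants: 5 methyl 3-[(1S,6S)-1-methyl-2-oxo-6-(prop-1-en-2-yl)cyclohexyl]propanoate
Product: 7 methyl 3-[(1S,6S)-1-methyl-6-(prop-1-en-2-yl)-2-(trifluoromethylsulfonyloxy)cyclohex-2-en-1-yl]propanoate, via potassium enolate 6 (not isolated)
Conditions: KHMDS (1.1 equiv), THF, −78 °C; PhNTf2 (1.15 equiv), −78 → 0 °C; 1 M HCl
Reagents that add atoms: N-phenylbis(trifluoromethanesulfonimide), O=S(=O)(N(c1ccccc1)S(=O)(=O)C(F)(F)F)C(F)(F)F
Why: Only the CH2 flank of the ketone can enolise and the ketone is far more acidic than the ester at −78 °C, so enol triflate formation is regiospecific and touches neither stereocentre.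

Step 3
Reactants: 7 methyl 3-[(1S,6S)-1-methyl-6-(prop-1-en-2-yl)-2-(trifluoromethylsulfonyloxy)cyclohex-2-en-1-yl]propanoate
Product: 8 methyl 3-[(1R,6S)-1-methyl-6-(prop-1-en-2-yl)cyclohex-2-en-1-yl]propanoate
Conditions: Pd(OAc)2 (5 mol%), PPh3 (10 mol%), HCO2H (2 equiv), n-Bu3N (3 equiv), DMF, 60 °C
Reagents that add atoms: none
Why: Pd(0)-catalysed formate hydrogenolysis of the enol triflate replaces OTf by H without affecting the isopropenyl group, the ester or either stereocentre (the descriptor change to 1R is only a priority change).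

Step 4
Reactants: 8 methyl 3-[(1R,6S)-1-methyl-6-(prop-1-en-2-yl)cyclohex-2-en-1-yl]propanoate
Product: 10 methyl 3-[(1R,6S)-1-methyl-4-oxo-6-(prop-1-en-2-yl)cyclohex-2-en-1-yl]propanoate, via allylic peroxide 9 (not isolated)
Conditions: Rh2(cap)4 (1 mol%), t-BuOOH (70% aq, 5 equiv), K2CO3 (0.5 equiv), CH2Cl2, rt
Reagents that add atoms: tert-butyl hydroperoxide, CC(C)(C)OO
Why: Rh(II)/tert-butylperoxyl allylic oxidation attacks the only ring-allylic CH2 (the other allylic terminus is quaternary, so the peroxide is trapped at the unhindered end), an isopropenyl group survives such conditions as in the valencene-to-nootkatone oxidation, and the mixed peroxide 9 collapses to the enone with both stereocentres unchanged.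

Step 5
Reactants: 10 methyl 3-[(1R,6S)-1-methyl-4-oxo-6-(prop-1-en-2-yl)cyclohex-2-en-1-yl]propanoate; 11 ethyl 1,3-dithiane-2-carboxylate; 12 3-methylbutanoyl chloride
Product: 15 methyl 3-[(7'S,8'S)-8'-methyl-2',4',5'-trioxo-3'-(propan-2-yl)-7'-(prop-1-en-2-yl)octahydrospiro[1,3-dithiane-2,1'-naphthalen]-8'-yl]propanoate, via lithium enolate 13 (not isolated), via 2-acyl ketone 14 (not isolated)
Conditions: 11 (1.2 equiv), LiHMDS (1.2 equiv), THF–DMPU, −78 °C; add 10, −78 → −20 °C; MgBr2·OEt2 (1.5 equiv), 12 (1.3 equiv), −78 → 0 °C; NaOMe (5 equiv), MeOH, 45 °C; 1 M HCl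
Reagents that add atoms: none
Why: Proposed new method: the sulfur-stabilised ester enolate of 11 is a glyoxylate acyl-anion equivalent that adds 1,4 to the only β-carbon of enone 10 (joining two normally electrophilic carbons), the regiodefined enolate 13 is C-acylated as its magnesium chelate to 14, and methoxide then drives Dieckmann closure of the side-chain α-carbanion onto the dithiane ester because only this closure gives an enolisable cyclic β-triketone while O-acyl, regioisomeric and bridged Claisen products revert; the new ring-fusion and isopropyl-bearing centres are epimer mixtures planarised in step 6 and the two existing stereocentres cannot enolise; the closest known reactions are Michael additions of lithiated 1,3-dithiane-2-carboxylates to cyclohexenones and Michael–Dieckmann (Hauser–Kraus type) annulations.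

Step 6
Reactants: 15 methyl 3-[(7'S,8'S)-8'-methyl-2',4',5'-trioxo-3'-(propan-2-yl)-7'-(prop-1-en-2-yl)octahydrospiro[1,3-dithiane-2,1'-naphthalen]-8'-yl]propanoate
Product: 17 methyl 3-[(1S,2S)-7-hydroxy-1-methyl-4,5,8-trioxo-6-(propan-2-yl)-2-(prop-1-en-2-yl)-1,2,3,4,5,8-hexahydronaphthalen-1-yl]propanoate, via benzenetriol 16 (not isolated)
Conditions: PhI(OCOCF3)2 (2.3 equiv), MeCN–H2O 9:1, 0 °C → rt
Reagents that add atoms: water, O
Why: Hypervalent-iodine oxidative dethioacetalisation unmasks the fourth carbonyl, the 1,2,4-trione tautomerises to the acyl-hydroxyhydroquinone 16, and a second equivalent of the same oxidant performs the hydroquinone-to-quinone oxidation to the stable hydroxy-p-quinone tautomer, while the quaternary centre and the β-positioned isopropenyl centre cannot epimerise.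

## Compound list

1 | 2-methylcyclohex-2-en-1-one | CC1=CCCCC1=O | starting material
2 | isopropenylmagnesium bromide (prop-1-en-2-ylmagnesium bromide) | C=C(C)[Mg]Br | starting material
3 | methyl acrylate | C=CC(=O)OC | starting material
4 | bromomagnesium (3S)-2-methyl-3-(prop-1-en-2-yl)cyclohex-1-en-1-olate | C=C(C)[C@@H]1CCCC(O[Mg]Br)=C1C | intermediate (not isolated)
5 | methyl 3-[(1S,6S)-1-methyl-2-oxo-6-(prop-1-en-2-yl)cyclohexyl]propanoate | C=C(C)[C@@H]1CCCC(=O)[C@@]1(C)CCC(=O)OC | intermediate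
6 | potassium (5S,6S)-6-(3-methoxy-3-oxopropyl)-6-methyl-5-(prop-1-en-2-yl)cyclohex-1-en-1-olate | C=C(C)[C@@H]1CCC=C(O[K])[C@@]1(C)CCC(=O)OC | intermediate (not isolated)
7 | methyl 3-[(1S,6S)-1-methyl-6-(prop-1-en-2-yl)-2-(trifluoromethylsulfonyloxy)cyclohex-2-en-1-yl]propanoate | C=C(C)[C@@H]1CCC=C(OS(=O)(=O)C(F)(F)F)[C@@]1(C)CCC(=O)OC | intermediate
8 | methyl 3-[(1R,6S)-1-methyl-6-(prop-1-en-2-yl)cyclohex-2-en-1-yl]propanoate | C=C(C)[C@@H]1CCC=C[C@@]1(C)CCC(=O)OC | intermediate
9 | methyl 3-[(1R,6S)-4-(tert-butylperoxy)-1-methyl-6-(prop-1-en-2-yl)cyclohex-2-en-1-yl]propanoate (C-4 epimers) | C=C(C)[C@@H]1CC(OOC(C)(C)C)C=C[C@@]1(C)CCC(=O)OC | intermediate (not isolated)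
10 | methyl 3-[(1R,6S)-1-methyl-4-oxo-6-(prop-1-en-2-yl)cyclohex-2-en-1-yl]propanoate | C=C(C)[C@@H]1CC(=O)C=C[C@@]1(C)CCC(=O)OC | intermediate
11 | ethyl 1,3-dithiane-2-carboxylate | CCOC(=O)C1SCCCS1 | starting material
12 | 3-methylbutanoyl chloride (isovaleryl chloride) | CC(C)CC(=O)Cl | starting material
13 | lithium (4S,5S)-3-[2-(ethoxycarbonyl)-1,3-dithian-2-yl]-4-(3-methoxy-3-oxopropyl)-4-methyl-5-(prop-1-en-2-yl)cyclohex-1-en-1-olate (C-3 epimers) | C=C(C)[C@@H]1CC(O[Li])=CC(C2(SCCCS2)C(=O)OCC)[C@@]1(C)CCC(=O)OC | intermediate (not isolated)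
14 | ethyl 2-[(5S,6S)-6-(3-methoxy-3-oxopropyl)-6-methyl-2-(3-methylbutanoyl)-3-oxo-5-(prop-1-en-2-yl)cyclohexyl]-1,3-dithiane-2-carboxylate (C-1/C-2 epimers, enolised) | C=C(C)[C@@H]1CC(=O)C(C(=O)CC(C)C)C(C2(SCCCS2)C(=O)OCC)[C@@]1(C)CCC(=O)OC | intermediate (not isolated)
15 | methyl 3-[(7'S,8'S)-8'-methyl-2',4',5'-trioxo-3'-(propan-2-yl)-7'-(prop-1-en-2-yl)octahydrospiro[1,3-dithiane-2,1'-naphthalen]-8'-yl]propanoate (drawn as the triketo tautomer; other centres as epimer mixtures) | C=C(C)[C@@H]1CC(=O)C2C(=O)C(C(C)C)C(=O)C3(SCCCS3)C2[C@@]1(C)CCC(=O)OC | intermediate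
16 | methyl 3-[(1S,2S)-5,7,8-trihydroxy-1-methyl-4-oxo-6-(propan-2-yl)-2-(prop-1-en-2-yl)-1,2,3,4-tetrahydronaphthalen-1-yl]propanoate | C=C(C)[C@@H]1CC(=O)c2c(O)c(C(C)C)c(O)c(O)c2[C@@]1(C)CCC(=O)OC | intermediate (not isolated)
17 | methyl 3-[(1S,2S)-7-hydroxy-1-methyl-4,5,8-trioxo-6-(propan-2-yl)-2-(prop-1-en-2-yl)-1,2,3,4,5,8-hexahydronaphthalen-1-yl]propanoate | C=C(C)[C@@H]1CC(=O)C2=C(C(=O)C(O)=C(C(C)C)C2=O)[C@@]1(C)CCC(=O)OC | target

## Step count and risks

Total step count: 6. Longest linear sequence: 6 steps (1 → 17; compounds 2, 3, 11 and 12 are purchased).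

**Most likely to fail, first: step 5.** The acyl-anion Michael addition is onto a β-carbon next to a quaternary centre, proton transfer can compete, and the hindered enolate may be O-acylated. The fallback moves the whole sequence into the Lewis-acid (Mukaiyama) manifold with isolable silyl intermediates. It sets out from 10. Ester 11 is converted (LDA, TMSCl) into 2-[ethoxy(trimethylsilyloxy)methylidene]-1,3-dithiane F1. F1 is added to 10 under TMSOTf or TiCl4 promotion (Mukaiyama–Michael) to give ethyl 2-[(5S,6S)-6-(3-methoxy-3-oxopropyl)-6-methyl-5-(prop-1-en-2-yl)-3-(trimethylsilyloxy)cyclohex-2-en-1-yl]-1,3-dithiane-2-carboxylate F2. The regiodefined silyl enol ether F2 is C-acylated with 12 and TiCl4 to give 14, now isolated, and NaOMe/MeOH closes ring C so that the sequence comes back to the route at 15.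

**Second: step 1.** The enantioselectivity of an alkenyl Grignard addition to an α-substituted enone is uncertain, and so is Michael trapping of the hindered magnesium enolate without acrylate oligomerisation. The fallback sets out from 1. The same Cu-catalysed conjugate addition of 2 is quenched with TMSCl/Et3N to isolate trimethyl{[(3S)-2-methyl-3-(prop-1-en-2-yl)cyclohex-1-en-1-yl]oxy}silane F3. F3 undergoes a Tf2NH-catalysed Mukaiyama–Michael addition to 3 (CH2Cl2, −78 °C), anti to the isopropenyl group, giving the silyl ketene acetal (2S,3S)-2-[3-methoxy-3-(trimethylsilyloxy)prop-2-en-1-yl]-2-methyl-3-(prop-1-en-2-yl)cyclohexan-1-one F4. Hydrolysis of F4 on work-up brings the sequence back to the route at 5.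

**Third: step 4.** Allylic oxidation may also attack the isopropenyl allylic positions or trap the allyl radical at the hindered end. The fallback replaces C–H oxidation by a Wharton carbonyl transposition and sets out from 5. IBX (DMSO/toluene, 70 °C) dehydrogenates 5 to methyl 3-[(1S,6S)-1-methyl-2-oxo-6-(prop-1-en-2-yl)cyclohex-3-en-1-yl]propanoate F5. Nucleophilic epoxidation (t-BuOOH, DBU) gives methyl 3-[(3S,4S)-3-methyl-2-oxo-4-(prop-1-en-2-yl)-7-oxabicyclo[4.1.0]heptan-3-yl]propanoate F6. Wharton rearrangement (N2H4·H2O, AcOH, MeOH) gives methyl 3-[(1R,6S)-4-hydroxy-1-methyl-6-(prop-1-en-2-yl)cyclohex-2-en-1-yl]propanoate F7. MnO2 oxidation of F7 comes back to the route at 10.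

Further compounds
F1 | step 5 | 2-[ethoxy(trimethylsilyloxy)methylidene]-1,3-dithiane | CCOC(O[Si](C)(C)C)=C1SCCCS1
F2 | step 5 | ethyl 2-[(5S,6S)-6-(3-methoxy-3-oxopropyl)-6-methyl-5-(prop-1-en-2-yl)-3-(trimethylsilyloxy)cyclohex-2-en-1-yl]-1,3-dithiane-2-carboxylate | C=C(C)[C@@H]1CC(O[Si](C)(C)C)=CC(C2(SCCCS2)C(=O)OCC)[C@@]1(C)CCC(=O)OC
F3 | step 1 | trimethyl{[(3S)-2-methyl-3-(prop-1-en-2-yl)cyclohex-1-en-1-yl]oxy}silane | C=C(C)[C@@H]1CCCC(O[Si](C)(C)C)=C1C
F4 | step 1 | (2S,3S)-2-[3-methoxy-3-(trimethylsilyloxy)prop-2-en-1-yl]-2-methyl-3-(prop-1-en-2-yl)cyclohexan-1-one | C=C(C)[C@@H]1CCCC(=O)[C@@]1(C)CC=C(OC)O[Si](C)(C)C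
F5 | step 4 | methyl 3-[(1S,6S)-1-methyl-2-oxo-6-(prop-1-en-2-yl)cyclohex-3-en-1-yl]propanoate | C=C(C)[C@@H]1CC=CC(=O)[C@@]1(C)CCC(=O)OC
F6 | step 4 | methyl 3-[(3S,4S)-3-methyl-2-oxo-4-(prop-1-en-2-yl)-7-oxabicyclo[4.1.0]heptan-3-yl]propanoate | C=C(C)[C@@H]1CC2OC2C(=O)[C@@]1(C)CCC(=O)OC
F7 | step 4 | methyl 3-[(1R,6S)-4-hydroxy-1-methyl-6-(prop-1-en-2-yl)cyclohex-2-en-1-yl]propanoate | C=C(C)[C@@H]1CC(O)C=C[C@@]1(C)CCC(=O)OC
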